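## Retrosynthetic overview

1. Target 16 comes from triol 15 by acetylation of the only unhindered (allylic C9) hydroxyl; the C4 methyl comes from a vinyl triflate by Suzuki coupling.
2. The side-chain tertiary C–O bond and E-olefin come from a prenyl terminus by a new aerobic selenium-catalysed ene-type hydroxylation (C–O bond formation).
3. Key C–O bond: C9–O and the C10 methylidene come from a C9=C10(CH3) cycloheptene by C6–OH-directed epoxidation, then epoxide-to-allylic-alcohol transposition.
4. The seven-membered ring is formed second, by ring-closing metathesis of an isopropenyl group (on C1) with an allyl group (on C7).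
5. The five-membered ring is bought as cyclopent-2-enone; a rhodium-catalysed asymmetric 1,4-addition/boron aldol with α-allylated (S)-citronellal sets C1, C5 and C6, while C7 and C11 come from the aldehyde.

Convention and assumption (one line): hydroazulene carbons are C1–C10 (C1/C5 ring fusion, CH3 on C4, OH on C6, side chain on C7, OAc on C9, =CH2 on C10), side-chain carbons carry primes (C2′ on C7), β is the face of the C6 hydroxyl, and (S)-citronellal is taken as an enantiopure commercial material.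

## Route

Step 1
Reactants: 1 (S)-citronellal; 2 allyl acetate
Product: 3 (2R,3S)-3,7-dimethyl-2-(prop-2-en-1-yl)oct-6-enal
Conditions: Pd(PPh3)4 (5 mol%), (R)-α,α-diphenylprolinol trimethylsilyl ether (20 mol%), DMSO, rt; short silica plug, used crude
Reagents that add atoms: none
Why: Enamine/π-allylpalladium dual catalysis (Tsuji–Trost α-allylation of an aldehyde): the E-enamine of 1 is shielded on one face by the catalyst, so C7 is set as 2R under catalyst control while C11 (3S) comes from citronellal, and crude 3 is used at once to avoid α-epimerisation.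

Step 2
Reactants: 3 (2R,3S)-3,7-dimethyl-2-(prop-2-en-1-yl)oct-6-enal; 4 cyclopent-2-en-1-one; 5 isopropenylmagnesium bromide; 6 B-methoxy-9-BBN
Product: 9 (2S,3S)-2-[(1S,2R,3S)-1-hydroxy-3,7-dimethyl-2-(prop-2-en-1-yl)oct-6-en-1-yl]-3-(prop-1-en-2-yl)cyclopentan-1-one, via B-isopropenyl-9-BBN 7 (not isolated), via boron enolate 8 (not isolated)
Conditions: 5 + 6, THF, −78 °C → rt, solvent switch to toluene; 4, [Rh(OMe)(cod)]2 (1.5 mol%), (S)-BINAP (3.3 mol%), toluene, 80 °C; then 3, −78 → −20 °C; MeOH/pH 7 buffer, 30% H2O2, 0 °C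
Reagents that add atoms: none
Why: Hayashi-type rhodium/(S)-BINAP asymmetric 1,4-addition of the alkenyl-9-BBN sets C1 (S) and gives a regiodefined boron E-enolate, whose Zimmerman–Traxler aldol with 3 occurs trans to the isopropenyl group (C5), anti (C6) and Felkin–Anh with respect to C7, a matched combination.

Step 3
Reactants: 9 (2S,3S)-2-[(1S,2R,3S)-1-hydroxy-3,7-dimethyl-2-(prop-2-en-1-yl)oct-6-en-1-yl]-3-(prop-1-en-2-yl)cyclopentan-1-one
Product: 10 (3aS,7R,8S,8aS)-8-hydroxy-4-methyl-7-[(2S)-6-methylhept-5-en-2-yl]-3,3a,6,7,8,8a-hexahydroazulen-1(2H)-one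
Conditions: second-generation Grubbs catalyst (5 mol%), CH2Cl2 (3 mM), 40 °C
Reagents that add atoms: none
Why: Ring-closing metathesis of the monosubstituted allyl olefin onto the neighbouring 1,1-disubstituted isopropenyl group closes the seven-membered ring as the trisubstituted C9=C10 olefin, the remote trisubstituted prenyl olefin being the slower partner for the ruthenium alkylidene.

Step 4
Reactants: 10 (3aS,7R,8S,8aS)-8-hydroxy-4-methyl-7-[(2S)-6-methylhept-5-en-2-yl]-3,3a,6,7,8,8a-hexahydroazulen-1(2H)-one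
Product: 11 (3aS,7R,8S,8aS)-8-hydroxy-4-methyl-7-[(2S)-6-methylhept-5-en-2-yl]-3,3a,6,7,8,8a-hexahydroazulen-1-yl trifluoromethanesulfonate
Conditions: LiN(SiMe3)2 (2.3 equiv), THF, −78 °C; PhNTf2 (1.2 equiv), −78 → 0 °C
Reagents that add atoms: N-phenylbis(trifluoromethanesulfonimide), O=S(=O)(N(c1ccccc1)S(=O)(=O)C(F)(F)F)C(F)(F)F
Why: Kinetic deprotonation of the alkoxide–ketone at the less hindered C3 methylene and O-triflation of the enolate (enol triflate formation) fixes the future C3=C4 position and leaves the five-membered ring as an electron-poor olefin that is inert to the oxidations that follow.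

Step 5
Reactants: 11 (3aS,7R,8S,8aS)-8-hydroxy-4-methyl-7-[(2S)-6-methylhept-5-en-2-yl]-3,3a,6,7,8,8a-hexahydroazulen-1-yl trifluoromethanesulfonate
Product: 12 9β,10β-epoxide of triflate 11 (oxirane cis to the C6 hydroxyl, C10 methyl α)
Conditions: VO(acac)2 (5 mol%), t-BuOOH (1.5 equiv, decane), CH2Cl2, 0 °C → rt
Reagents that add atoms: tert-butyl hydroperoxide, CC(C)(C)OO
Why: Sharpless-type hydroxyl-directed vanadium epoxidation: the C6 hydroxyl delivers the peroxide across the seven-membered ring to the β face of the C9=C10 olefin, forming the C9–O bond with the required configuration, while the undirected prenyl olefin and the vinyl triflate are left alone.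

Step 6
Reactants: 12 9β,10β-epoxide of triflate 11
Product: 13 (3aS,5R,7R,8S,8aS)-5,8-dihydroxy-4-methylidene-7-[(2S)-6-methylhept-5-en-2-yl]-3,3a,4,5,6,7,8,8a-octahydroazulen-1-yl trifluoromethanesulfonate
Conditions: Et2Al(TMP) (4 equiv; made in the flask from 2,2,6,6-tetramethylpiperidine, n-BuLi and Et2AlCl), toluene, 0 °C → rt; aq. Rochelle salt
Reagents that add atoms: none
Why: Yamamoto-type aluminium amide epoxide-to-allylic-alcohol isomerisation: the syn β-elimination can only take a hydrogen from the C10 methyl (H1 is anti to the oxirane oxygen), so the tertiary C10–O bond opens, C9–O stays untouched, and the methylidene and the 9β-hydroxyl arise together.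

Step 7
Reactants: 13 (3aS,5R,7R,8S,8aS)-5,8-dihydroxy-4-methylidene-7-[(2S)-6-methylhept-5-en-2-yl]-3,3a,4,5,6,7,8,8a-octahydroazulen-1-yl trifluoromethanesulfonate
Product: 14 (3aS,5R,7R,8S,8aS)-5,8-dihydroxy-7-[(2S,4E)-6-hydroxy-6-methylhept-4-en-2-yl]-4-methylidene-3,3a,4,5,6,7,8,8a-octahydroazulen-1-yl trifluoromethanesulfonate
Conditions: (PhSe)2 (10 mol%), 2,4,6-tris(4-methoxyphenyl)pyrylium tetrafluoroborate (5 mol%), O2 (1 atm), 465 nm LED, MeCN/H2O 9:1, rt
Reagents that add atoms: water, O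
Why: Proposed new method: photo-aerobically generated PhSe+ (a selenium π-acid) forms a seleniranium ion at the most electron-rich, least hindered olefin (the prenyl terminus; the vinyl triflate is electron-poor and the C10 methylidene is deactivated by the allylic C9–OH), water opens it at the tertiary C6′ (Markovnikov), and oxidative deselenenylation of the β-hydroxy selenide can only take a hydrogen from C4′, giving the E-C4′=C5′ tertiary allylic alcohol and returning the catalyst; the closest known reactions are the stoichiometric Sharpless–Lauer hydroxyselenation/selenoxide elimination and selenium-π-acid allylic esterification and amination, neither shown catalytically with water on an unactivated trisubstituted olefin.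

Step 8
Reactants: 14 (3aS,5R,7R,8S,8aS)-5,8-dihydroxy-7-[(2S,4E)-6-hydroxy-6-methylhept-4-en-2-yl]-4-methylidene-3,3a,4,5,6,7,8,8a-octahydroazulen-1-yl trifluoromethanesulfonate
Product: 15 (3aR,4S,5R,7R,8aS)-5-[(2S,4E)-6-hydroxy-6-methylhept-4-en-2-yl]-3-methyl-8-methylidene-1,3a,4,5,6,7,8,8a-octahydroazulene-4,7-diol
Conditions: MeB(OH)2 (3 equiv), Pd(PPh3)4 (5 mol%), K3PO4 (3 equiv), 1,4-dioxane/H2O 10:1, 80 °C
Reagents that add atoms: methylboronic acid, CB(O)O
Why: Suzuki–Miyaura methylation of the vinyl triflate installs the C4 methyl on the C3=C4 olefin without touching the free hydroxyls or any stereocentre.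

Step 9
Reactants: 15 (3aR,4S,5R,7R,8aS)-5-[(2S,4E)-6-hydroxy-6-methylhept-4-en-2-yl]-3-methyl-8-methylidene-1,3a,4,5,6,7,8,8a-octahydroazulene-4,7-diol
Product: 16 (3aR,4S,5R,7R,8aS)-4-hydroxy-5-[(2S,4E)-6-hydroxy-6-methylhept-4-en-2-yl]-3-methyl-8-methylidene-1,3a,4,5,6,7,8,8a-octahydroazulen-7-yl acetate
Conditions: Ac2O (1.2 equiv), pyridine, CH2Cl2, 0 °C
Reagents that add atoms: acetic anhydride, CC(=O)OC(C)=O
Why: Sterically controlled acylation: the allylic C9 hydroxyl is the only unhindered one (C6–OH is flanked by two methine carbons and C6′–OH is tertiary), so one equivalent of anhydride gives the 9-monoacetate, which is the target.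

## Compound list

1 | (S)-citronellal | O=CC[C@@H](C)CCC=C(C)C | starting material
2 | allyl acetate | C=CCOC(C)=O | starting material
3 | (2R,3S)-3,7-dimethyl-2-(prop-2-en-1-yl)oct-6-enal | O=C[C@@H]([C@@H](C)CCC=C(C)C)CC=C | intermediate
4 | cyclopent-2-en-1-one | O=C1C=CCC1 | starting material
5 | isopropenylmagnesium bromide | C=C(C)[Mg]Br | starting material
6 | B-methoxy-9-BBN (9-methoxy-9-borabicyclo[3.3.1]nonane) | COB1C2CCCC1CCC2 | starting material
7 | B-isopropenyl-9-BBN | C=C(C)B1C2CCCC1CCC2 | intermediate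
8 | boron enolate, 9-{[(3S)-3-(prop-1-en-2-yl)cyclopent-1-en-1-yl]oxy}-9-borabicyclo[3.3.1]nonane | C=C(C)[C@H]1CCC(OB2C3CCCC2CCC3)=C1 | intermediate
9 | (2S,3S)-2-[(1S,2R,3S)-1-hydroxy-3,7-dimethyl-2-(prop-2-en-1-yl)oct-6-en-1-yl]-3-(prop-1-en-2-yl)cyclopentan-1-one | C=C(C)[C@H]1CCC(=O)[C@@H]1[C@@H](O)[C@@H]([C@@H](C)CCC=C(C)C)CC=C | intermediate
10 | (3aS,7R,8S,8aS)-8-hydroxy-4-methyl-7-[(2S)-6-methylhept-5-en-2-yl]-3,3a,6,7,8,8a-hexahydroazulen-1(2H)-one | CC=1[C@H]2CCC(=O)[C@@H]2[C@@H](O)[C@@H]([C@@H](C)CCC=C(C)C)CC=1 | intermediate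
11 | (3aS,7R,8S,8aS)-8-hydroxy-4-methyl-7-[(2S)-6-methylhept-5-en-2-yl]-3,3a,6,7,8,8a-hexahydroazulen-1-yl trifluoromethanesulfonate | CC=1[C@H]2CC=C(OS(=O)(=O)C(F)(F)F)[C@@H]2[C@@H](O)[C@@H]([C@@H](C)CCC=C(C)C)CC=1 | intermediate
12 | 9β,10β-epoxide of triflate 11 (oxirane cis to the C6 hydroxyl, C10 methyl α) | C[C@]12[C@H]3CC=C(OS(=O)(=O)C(F)(F)F)[C@@H]3[C@@H](O)[C@@H]([C@@H](C)CCC=C(C)C)C[C@H]1O2 | intermediate
13 | (3aS,5R,7R,8S,8aS)-5,8-dihydroxy-4-methylidene-7-[(2S)-6-methylhept-5-en-2-yl]-3,3a,4,5,6,7,8,8a-octahydroazulen-1-yl trifluoromethanesulfonate | C=C1[C@H]2CC=C(OS(=O)(=O)C(F)(F)F)[C@@H]2[C@@H](O)[C@@H]([C@@H](C)CCC=C(C)C)C[C@H]1O | intermediate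
14 | (3aS,5R,7R,8S,8aS)-5,8-dihydroxy-7-[(2S,4E)-6-hydroxy-6-methylhept-4-en-2-yl]-4-methylidene-3,3a,4,5,6,7,8,8a-octahydroazulen-1-yl trifluoromethanesulfonate | C=C1[C@H]2CC=C(OS(=O)(=O)C(F)(F)F)[C@@H]2[C@@H](O)[C@@H]([C@@H](C)C/C=C/C(C)(C)O)C[C@H]1O | intermediate
15 | (3aR,4S,5R,7R,8aS)-5-[(2S,4E)-6-hydroxy-6-methylhept-4-en-2-yl]-3-methyl-8-methylidene-1,3a,4,5,6,7,8,8a-octahydroazulene-4,7-diol | C=C1[C@H]2CC=C(C)[C@@H]2[C@@H](O)[C@@H]([C@@H](C)C/C=C/C(C)(C)O)C[C@H]1O | intermediate
16 | (3aR,4S,5R,7R,8aS)-4-hydroxy-5-[(2S,4E)-6-hydroxy-6-methylhept-4-en-2-yl]-3-methyl-8-methylidene-1,3a,4,5,6,7,8,8a-octahydroazulen-7-yl acetate | C=C1[C@H]2CC=C(C)[C@@H]2[C@@H](O)[C@@H]([C@@H](C)C/C=C/C(C)(C)O)C[C@H]1OC(C)=O | target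

## Step count and weak points

Total step count: 9. Longest linear sequence: 9 steps (1 → 16).

The three steps most likely to fail are steps 2, 3 and 7.

**Step 2 (three-component coupling).** The alkenyl-9-BBN may transmetalate sluggishly, or the boron aldol may give poor diastereoselectivity. The fallback sets out from 4 (with 5 and 3) and returns at 9. Copper-catalysed asymmetric conjugate addition of 5 to 4 (CuBr·SMe2, the enantiomer of the ferrocenyl diphosphine 1-[2-(diphenylphosphino)ferrocenyl]ethyldicyclohexylphosphine that gives the 3S adduct, t-BuOMe, −78 °C), followed by trapping with Me3SiCl/Et3N, gives the regiodefined silyl enol ether (S)-trimethyl{[3-(prop-1-en-2-yl)cyclopent-1-en-1-yl]oxy}silane F1. MeLi in THF then releases the lithium enolate, which is transmetalated with ZnCl2 and combined with 3 at −78 °C in a Noyori-type zinc-enolate aldol. Adducts arising from the minor enolate enantiomer are diastereomers of 9 and are removed by chromatography.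

**Step 3 (ring-closing metathesis).** The prenyl olefin may compete with the isopropenyl group for the allyl-derived alkylidene. The fallback sets out from 9 and returns at 10. mCPBA (1.0 equiv, NaHCO3, CH2Cl2, −20 °C) epoxidises only the trisubstituted prenyl olefin and gives (2S,3S)-2-[(1S,2R,3S)-5-(3,3-dimethyloxiran-2-yl)-1-hydroxy-3-methyl-2-(prop-2-en-1-yl)pentyl]-3-(prop-1-en-2-yl)cyclopentan-1-one F2 (either oxirane epimer). Metathesis under the conditions of step 3 then has only one possible partner and gives (3aS,7R,8S,8aS)-7-[(2S)-4-(3,3-dimethyloxiran-2-yl)butan-2-yl]-8-hydroxy-4-methyl-3,3a,6,7,8,8a-hexahydroazulen-1(2H)-one F3. Deoxygenation with Ph3P=Se and CF3CO2H in CH2Cl2 at rt restores the prenyl olefin.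

**Step 7 (proposed new hydroxylation).** Catalyst turnover may fail, or the selenium electrophile may instead engage the C10 methylidene with transannular capture by the C6 hydroxyl. The fallback uses known chemistry, sets out from 13 and returns at 14. A Schenck ene reaction with singlet oxygen (O2, tetraphenylporphyrin, visible light, CH2Cl2, 0 °C) engages only the trisubstituted prenyl olefin. It gives (3aS,5R,7R,8S,8aS)-7-[(2S,4E)-6-hydroperoxy-6-methylhept-4-en-2-yl]-5,8-dihydroxy-4-methylidene-3,3a,4,5,6,7,8,8a-octahydroazulen-1-yl trifluoromethanesulfonate F4, formed alongside its secondary regioisomer in roughly equal amounts. PPh3 added to the same flask reduces F4 to 14, which is separated by chromatography.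

## Further compounds

F1 | step 2 | (S)-trimethyl{[3-(prop-1-en-2-yl)cyclopent-1-en-1-yl]oxy}silane | C=C(C)[C@H]1CCC(O[Si](C)(C)C)=C1
F2 | step 3 | (2S,3S)-2-[(1S,2R,3S)-5-(3,3-dimethyloxiran-2-yl)-1-hydroxy-3-methyl-2-(prop-2-en-1-yl)pentyl]-3-(prop-1-en-2-yl)cyclopentan-1-one | C=C(C)[C@H]1CCC(=O)[C@@H]1[C@@H](O)[C@@H]([C@@H](C)CCC1OC1(C)C)CC=C
F3 | step 3 | (3aS,7R,8S,8aS)-7-[(2S)-4-(3,3-dimethyloxiran-2-yl)butan-2-yl]-8-hydroxy-4-methyl-3,3a,6,7,8,8a-hexahydroazulen-1(2H)-one | CC=1[C@H]2CCC(=O)[C@@H]2[C@@H](O)[C@@H]([C@@H](C)CCC3OC3(C)C)CC=1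
F4 | step 7 | (3aS,5R,7R,8S,8aS)-7-[(2S,4E)-6-hydroperoxy-6-methylhept-4-en-2-yl]-5,8-dihydroxy-4-methylidene-3,3a,4,5,6,7,8,8a-octahydroazulen-1-yl trifluoromethanesulfonate | C=C1[C@H]2CC=C(OS(=O)(=O)C(F)(F)F)[C@@H]2[C@@H](O)[C@@H]([C@@H](C)C/C=C/C(C)(C)OO)C[C@H]1O
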